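**Plan**

- Retrosynthesis: remove the acetate, then cut O16–C15 (ring D, alkynol cycloisomerization), C14–C15 (alkyne homologation), O9–C13 (ring C, epoxide opening), C13–C14 and C13–C16 (two CH2 units added to a lactone carbonyl), the C9–O bond (C–H oxidation), the C6 oxygen (allylic oxidation of a 7-ene) and finally C4–C5, C9–C10 and C8–O.
- Enabling feature (labdane numbering throughout): rings A and B carry the C4 gem-dimethyl, C10 methyl and C8 methyl in a head-to-tail isoprenoid pattern, and the C9 side chain ends three carbons out at C13. With C13 as a carboxyl group, an acyclic E,E-triene acid can fold and close rings A and B and a temporary lactone in one cation cascade.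
- Forward: farnesyl bromide and malonate give farnesylacetic acid; step 3 closes rings A and B plus a six-membered 8α,13-lactone. The lactone is opened to the 7-ene, which is taken to the 7-en-6-one, the 8α-methyl ketone and the 9α,13-spirolactone. C13 is then rebuilt as an ethynyl epoxide, ring C (oxolane) closes in step 16, ring D (dihydrofuran) in step 17, and the acetate goes on last.
- Stereochemistry: C5, C10 and H9 come from the chiral proton source and the E,E geometry; C8 from axial protonation in the lithium–ammonia reduction; C9–O from a retentive C–H oxidation; C6 from α-face hydride delivery; C13 from a Sharpless epoxidation (reagent control) followed by inversion in the ring C closure.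

Key step: step 3

Remark: the (R)-configured Brønsted acid is taken to give the natural series (H5 α, C10 methyl β), as in related proton-initiated closures; crystalline lactone 6 would be recrystallised to raise the enantiomeric purity.

**Step 1**
Reactants: 1 (2E,6E)-farnesyl bromide; 2 dimethyl malonate
Product: 3 dimethyl 2-[(2E,6E)-3,7,11-trimethyldodeca-2,6,10-trien-1-yl]malonate
Conditions: NaH (1.0 equiv), 2 (3 equiv), THF, 0 °C; then 1, 0 °C → rt
Reagents that add atoms: none
Why: Malonic ester alkylation (SN2) of the primary allylic bromide by sodiomalonate, run with excess malonate to suppress dialkylation, leaves both E alkenes untouched.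

**Step 2**
Reactants: 3 dimethyl 2-[(2E,6E)-3,7,11-trimethyldodeca-2,6,10-trien-1-yl]malonate
Product: 5 (4E,8E)-5,9,13-trimethyltetradeca-4,8,12-trienoic acid (farnesylacetic acid), via farnesylmalonic acid 4 (not isolated)
Conditions: KOH, MeOH/H2O, 70 °C; cold 1 M HCl to pH 2, extract; crude diacid in pyridine, 110 °C
Reagents that add atoms: potassium hydroxide, [K+].[OH-]
Why: Saponification gives the malonic acid, which loses CO2 on heating in pyridine (malonic acid decarboxylation) without strong acid that could touch the trisubstituted alkenes.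

**Step 3**
Reactants: 5 (4E,8E)-5,9,13-trimethyltetradeca-4,8,12-trienoic acid
Product: 6 (+)-ambreinolide, the 8α,13-lactone of 8-hydroxy-14,15,16-trinorlabdan-13-oic acid (H5 α, H9 α, C10 methyl β, C8 methyl β)
Conditions: (R)-2-(2-fluorobenzyloxy)-2′-hydroxy-1,1′-binaphthyl·SnCl4 (2 equiv), toluene, −78 °C, 3 d; recrystallise
Reagents that add atoms: none
Why: Brønsted acid-initiated cationic polyene cyclization (closest known type: Lewis acid-assisted chiral Brønsted acid cyclization of homopolyprenyl acids and alcohols): the tin-activated BINOL hydroxyl protonates C3 of the terminal C3=C4 alkene, the C4 cation is taken by the C5=C10 alkene, the C10 cation by the C8=C9 alkene and the C8 cation by the carboxyl oxygen, all in one antiperiplanar chair–chair sequence. Ring A closes 6-endo-trig (C4–C5), ring B closes 6-endo-trig (C9–C10), and the six-membered lactone closes by oxygen capture of the tertiary C8 cation (endo with respect to the former C8=C9 alkene). C5 and C10 follow from anti addition across the E C5=C10 alkene (H5 α, C10 methyl β, trans fusion), and C9 and C8 from anti addition across the E C8=C9 alkene (H9 α, C8 oxygen α and equatorial, C8 methyl β and axial). The absolute sense is fixed in the first closure, where the chiral acid protonates one enantioface of the terminal alkene while C5 attacks from the opposite side; the relative configuration is carried by the E,E geometry. The step needs enantioface selection and a complete chair–chair fold instead of early proton loss, which the rigid (R)-acid, the low temperature and the internal carboxyl terminator are expected to secure.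

**Step 4**
Reactants: 6 (+)-ambreinolide
Product: 7 methyl 14,15,16-trinorlabd-7-en-13-oate
Conditions: conc. H2SO4 (3 equiv), MeOH, 0 °C → rt; chromatography on AgNO3-impregnated SiO2
Reagents that add atoms: methanol, CO
Why: Acid-mediated transesterification with E1 loss of the tertiary C8 oxygen, in which the C8 cation should shed a C7 proton to give the trisubstituted Saytzeff 7-ene while the methyl ester blocks re-lactonization, with 8(17)- and 8-ene isomers removed on silver nitrate silica.

**Step 5**
Reactants: 7 methyl 14,15,16-trinorlabd-7-en-13-oate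
Product: 8 methyl 6-oxo-14,15,16-trinorlabd-7-en-13-oate
Conditions: CrO3, 3,5-dimethylpyrazole, CH2Cl2, −20 °C
Reagents that add atoms: chromium trioxide, O=[Cr](=O)=O
Why: Chromium-based allylic oxidation attacks the only allylic methylene, C6, and gives the conjugated 7-en-6-one, as it does on drim-7-enes and steroidal 5-enes.

**Step 6**
Reactants: 8 methyl 6-oxo-14,15,16-trinorlabd-7-en-13-oate
Product: 9 6-oxo-14,15,16-trinorlabd-7-en-13-oic acid
Conditions: LiOH, THF/MeOH/H2O, rt; then 1 M HCl
Reagents that add atoms: lithium hydroxide, [Li+].[OH-]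
Why: Ester saponification frees the carboxylate, which is inert to dissolving metal in the next step and serves as the directing group in step 8.

**Step 7**
Reactants: 9 6-oxo-14,15,16-trinorlabd-7-en-13-oic acid
Product: 10 6-oxo-14,15,16-trinorlabdan-13-oic acid (8α-methyl, H8 β, H9 α)
Conditions: Li (5 equiv), NH3/THF, −78 °C; NH4Cl; then 1 M HCl
Reagents that add atoms: none
Why: Dissolving-metal (Birch-type) enone reduction, in which the β-carbanion at C8 is protonated axially from the β face so that the methyl group ends equatorial (8α, the thermodynamic arrangement, trans to the C9 side chain), while the lithium enolate shields C6 from over-reduction until the quench.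

**Step 8**
Reactants: 10 6-oxo-14,15,16-trinorlabdan-13-oic acid
Product: 11 6-oxo-14,15,16-trinorlabdan-13,9α-olide (spiro γ-lactone, ring oxygen α at C9)
Conditions: [Fe((S,S)-PDP)(MeCN)2](SbF6)2 (3 × 5 mol %), H2O2 (50 % aq, 3 × 1.2 equiv), MeCN, rt (PDP = 1,1′-bis(pyridin-2-ylmethyl)-2,2′-bipyrrolidine)
Reagents that add atoms: hydrogen peroxide, OO
Why: Carboxylate-directed iron-catalysed C–H oxidation (hydrogen abstraction and rebound by the oxo species of the Fe(PDP) catalyst, then lactonization) reaches the tertiary γ-C–H at C9 through a five-membered-lactone geometry and proceeds with retention, so the oxygen sits on the α face where H9 was, while the C6 ketone deactivates C5–H and C7–H.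

**Step 9**
Reactants: 11 6-oxo-14,15,16-trinorlabdan-13,9α-olide
Product: 12 6β-hydroxy-14,15,16-trinorlabdan-13,9α-olide
Conditions: NaBH4, MeOH, 0 °C
Reagents that add atoms: none
Why: Hydride reduction of the hindered C6 ketone comes from the open α face, because the β face is screened by the syn-axial C10 and C4β methyl groups, and gives the axial 6β-alcohol while the γ-lactone is untouched at 0 °C.

**Step 10**
Reactants: 12 6β-hydroxy-14,15,16-trinorlabdan-13,9α-olide
Product: 14 16-(trimethylsilyl)-15-norlabd-13(14)-ene-6β,9α-diol, via bis(silylmethyl) carbinol 13 (not isolated)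
Conditions: Me3SiCH2MgCl (6 equiv), CeCl3 (6 equiv), THF, −78 °C → rt; then SiO2, CH2Cl2, rt
Reagents that add atoms: (trimethylsilyl)methylmagnesium chloride, C[Si](C)(C)C[Mg]Cl
Why: Ester-to-allylsilane conversion, in which the cerium-modified Grignard reagent adds twice to the lactone carbonyl without enolization and Peterson elimination of one β-silyl alcohol on silica leaves the 2-substituted allylsilane and the free 9α-hydroxyl.

**Step 11**
Reactants: 14 16-(trimethylsilyl)-15-norlabd-13(14)-ene-6β,9α-diol
Product: 15 6β,9α-bis(triethylsilyloxy)-16-(trimethylsilyl)-15-norlabd-13(14)-ene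
Conditions: Et3SiOTf (4 equiv), 2,6-lutidine, CH2Cl2, 0 °C → rt
Reagents that add atoms: triethylsilyl trifluoromethanesulfonate, CC[Si](CC)(CC)OS(=O)(=O)C(F)(F)F
Why: Silyl triflate silylation caps both hindered hydroxyls, so that the tertiary 9-OH cannot open the epoxides of the following steps before the two carbon arms on C13 have been differentiated.

**Step 12**
Reactants: 15 6β,9α-bis(triethylsilyloxy)-16-(trimethylsilyl)-15-norlabd-13(14)-ene
Product: 17 6β,9α-bis(triethylsilyloxy)-15-norlabd-13(16)-en-14-ol, via epoxysilane 16 (not isolated)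
Conditions: mCPBA, NaHCO3, CH2Cl2, 0 °C; then PPTS (cat.), MeOH, 0 °C
Reagents that add atoms: meta-chloroperoxybenzoic acid, O=C(OO)c1cccc(Cl)c1
Why: Epoxidation of the electron-rich allylsilane followed by acid-triggered β-silyl (Peterson-type) opening transposes the alkene and delivers the 2-substituted allylic alcohol, the C13 centre of the transient epoxide being erased.

**Step 13**
Reactants: 17 6β,9α-bis(triethylsilyloxy)-15-norlabd-13(16)-en-14-ol
Product: 18 (13R)-13,16-epoxy-6β,9α-bis(triethylsilyloxy)-15-norlabdan-14-ol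
Conditions: Ti(OiPr)4 (10 mol %), D-(−)-diisopropyl tartrate (12 mol %), t-BuOOH (in decane), 4 Å MS, CH2Cl2, −20 °C
Reagents that add atoms: tert-butyl hydroperoxide, CC(C)(C)OO
Why: Sharpless asymmetric epoxidation, in which the Ti(OiPr)4–D-(−)-tartrate catalyst selects the enantioface of the 1,1-disubstituted allylic alcohol and sets C13 as R by reagent control, which is needed because the C1 and C17 flanks of the C9 side chain are nearly mirror-related and give no reliable substrate bias at C13.

**Step 14**
Reactants: 18 (13R)-13,16-epoxy-6β,9α-bis(triethylsilyloxy)-15-norlabdan-14-ol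
Product: 19 (13S)-13,16-epoxy-6β,9α-bis(triethylsilyloxy)-15-norlabdan-14-al
Conditions: Dess–Martin periodinane, NaHCO3, CH2Cl2, 0 °C → rt
Reagents that add atoms: none
Why: Dess–Martin oxidation under bicarbonate buffering gives the α,α-disubstituted epoxy aldehyde, which has no α-hydrogen and cannot epimerize (the descriptor changes only through the priority rules).

**Step 15**
Reactants: 19 (13S)-13,16-epoxy-6β,9α-bis(triethylsilyloxy)-15-norlabdan-14-al
Product: 20 (13R)-13,16-epoxy-6β,9α-bis(triethylsilyloxy)labd-14-yne
Conditions: dimethyl (1-diazo-2-oxopropyl)phosphonate, K2CO3, MeOH, 0 °C → rt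
Reagents that add atoms: dimethyl (1-diazo-2-oxopropyl)phosphonate, CC(=O)C(=[N+]=[N-])P(=O)(OC)OC
Why: Ohira–Bestmann (Seyferth–Gilbert) homologation turns the aldehyde into the terminal alkyne under mild carbonate conditions that spare the epoxide and silyl ethers, adding C15 and marking the C14 arm as distinct from the epoxide CH2 (C16).

**Step 16**
Reactants: 20 (13R)-13,16-epoxy-6β,9α-bis(triethylsilyloxy)labd-14-yne
Product: 22 (13S)-9α,13-epoxylabd-14-yne-6β,16-diol, via epoxy diol 21 (not isolated)
Conditions: Bu4NF/AcOH (1:1), THF, rt → 40 °C; then CSA (10 mol %), CH2Cl2, 0 °C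
Reagents that add atoms: none
Why: Fluoride desilylation followed by acid-catalysed 5-exo-tet epoxide opening, in which the 9α-OH attacks the tertiary propargylic C13 from the side opposite the epoxide oxygen, so that C13 is inverted to S, ring C is closed and the primary 16-OH is released.

**Step 17**
Reactants: 22 (13S)-9α,13-epoxylabd-14-yne-6β,16-diol
Product: 23 (13S)-9α,13:15,16-diepoxylabd-14-en-6β-ol
Conditions: Mo(CO)6 (30 mol %), Et3N, Et2O, hν (350 nm), rt
Reagents that add atoms: none
Why: Alkynol cycloisomerization through a vinylidene complex of the Mo(CO)5 fragment, which is captured by the 16-OH at C15 (5-endo) and protodemetalated to the 2,3-dihydrofuran under basic, acid-free conditions that preserve the acid-labile allylic ether at C13.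

**Step 18**
Reactants: 23 (13S)-9α,13:15,16-diepoxylabd-14-en-6β-ol
Product: 24 (13S)-9α,13:15,16-diepoxylabd-14-en-6β-yl acetate (target)
Conditions: Ac2O, DMAP, Et3N, CH2Cl2, 40 °C
Reagents that add atoms: acetic anhydride, CC(=O)OC(C)=O
Why: DMAP-catalysed acylation of the hindered axial 6β-hydroxyl with acetic anhydride runs under basic conditions that the enol ether tolerates.

**Compound list**

1 | (2E,6E)-farnesyl bromide | CC(C)=CCC/C(C)=C/CC/C(C)=C/CBr | starting material
2 | dimethyl malonate | COC(=O)CC(=O)OC | starting material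
3 | dimethyl 2-[(2E,6E)-3,7,11-trimethyldodeca-2,6,10-trien-1-yl]malonate | CC(C)=CCC/C(C)=C/CC/C(C)=C/CC(C(=O)OC)C(=O)OC | intermediate
4 | (2E,6E)-farnesylmalonic acid | CC(C)=CCC/C(C)=C/CC/C(C)=C/CC(C(=O)O)C(=O)O | intermediate
5 | (4E,8E)-5,9,13-trimethyltetradeca-4,8,12-trienoic acid (farnesylacetic acid) | CC(C)=CCC/C(C)=C/CC/C(C)=C/CCC(=O)O | intermediate
6 | (+)-ambreinolide, 8α,13-lactone of 8-hydroxy-14,15,16-trinorlabdan-13-oic acid | C1C[C@@]3(C)OC(=O)CC[C@@H]3[C@@]2(C)CCCC(C)(C)[C@H]12 | intermediate
7 | methyl 14,15,16-trinorlabd-7-en-13-oate | C1C=C(C)[C@H](CCC(=O)OC)[C@@]2(C)CCCC(C)(C)[C@H]12 | intermediate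
8 | methyl 6-oxo-14,15,16-trinorlabd-7-en-13-oate | O=C1C=C(C)[C@H](CCC(=O)OC)[C@@]2(C)CCCC(C)(C)[C@H]12 | intermediate
9 | 6-oxo-14,15,16-trinorlabd-7-en-13-oic acid | O=C1C=C(C)[C@H](CCC(=O)O)[C@@]2(C)CCCC(C)(C)[C@H]12 | intermediate
10 | 6-oxo-14,15,16-trinorlabdan-13-oic acid (8α-methyl, H9 α) | O=C1C[C@@H](C)[C@H](CCC(=O)O)[C@@]2(C)CCCC(C)(C)[C@H]12 | intermediate
11 | 6-oxo-14,15,16-trinorlabdan-13,9α-olide | O=C1C[C@@H](C)[C@]2(CCC(=O)O2)[C@@]2(C)CCCC(C)(C)[C@H]12 | intermediate
12 | 6β-hydroxy-14,15,16-trinorlabdan-13,9α-olide | O[C@@H]1C[C@@H](C)[C@]2(CCC(=O)O2)[C@@]2(C)CCCC(C)(C)[C@H]12 | intermediate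
13 | 14,16-bis(trimethylsilyl)-15-norlabdane-6β,9α,13-triol | O[C@@H]1C[C@@H](C)[C@](O)(CCC(O)(C[Si](C)(C)C)C[Si](C)(C)C)[C@@]2(C)CCCC(C)(C)[C@H]12 | intermediate
14 | 16-(trimethylsilyl)-15-norlabd-13(14)-ene-6β,9α-diol | O[C@@H]1C[C@@H](C)[C@](O)(CCC(=C)C[Si](C)(C)C)[C@@]2(C)CCCC(C)(C)[C@H]12 | intermediate
15 | 6β,9α-bis(triethylsilyloxy)-16-(trimethylsilyl)-15-norlabd-13(14)-ene | CC[Si](CC)(CC)O[C@@H]1C[C@@H](C)[C@](O[Si](CC)(CC)CC)(CCC(=C)C[Si](C)(C)C)[C@@]2(C)CCCC(C)(C)[C@H]12 | intermediate
16 | 13,14-epoxy-6β,9α-bis(triethylsilyloxy)-16-(trimethylsilyl)-15-norlabdane (both C13 epimers) | CC[Si](CC)(CC)O[C@@H]1C[C@@H](C)[C@](O[Si](CC)(CC)CC)(CCC3(C[Si](C)(C)C)CO3)[C@@]2(C)CCCC(C)(C)[C@H]12 | intermediate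
17 | 6β,9α-bis(triethylsilyloxy)-15-norlabd-13(16)-en-14-ol | CC[Si](CC)(CC)O[C@@H]1C[C@@H](C)[C@](O[Si](CC)(CC)CC)(CCC(=C)CO)[C@@]2(C)CCCC(C)(C)[C@H]12 | intermediate
18 | (13R)-13,16-epoxy-6β,9α-bis(triethylsilyloxy)-15-norlabdan-14-ol | CC[Si](CC)(CC)O[C@@H]1C[C@@H](C)[C@](O[Si](CC)(CC)CC)(CC[C@@]3(CO)CO3)[C@@]2(C)CCCC(C)(C)[C@H]12 | intermediate
19 | (13S)-13,16-epoxy-6β,9α-bis(triethylsilyloxy)-15-norlabdan-14-al | CC[Si](CC)(CC)O[C@@H]1C[C@@H](C)[C@](O[Si](CC)(CC)CC)(CC[C@@]3(C=O)CO3)[C@@]2(C)CCCC(C)(C)[C@H]12 | intermediate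
20 | (13R)-13,16-epoxy-6β,9α-bis(triethylsilyloxy)labd-14-yne | CC[Si](CC)(CC)O[C@@H]1C[C@@H](C)[C@](O[Si](CC)(CC)CC)(CC[C@@]3(C#C)CO3)[C@@]2(C)CCCC(C)(C)[C@H]12 | intermediate
21 | (13R)-13,16-epoxylabd-14-yne-6β,9α-diol | O[C@@H]1C[C@@H](C)[C@](O)(CC[C@@]3(C#C)CO3)[C@@]2(C)CCCC(C)(C)[C@H]12 | intermediate
22 | (13S)-9α,13-epoxylabd-14-yne-6β,16-diol | O[C@@H]1C[C@@H](C)[C@]2(CC[C@](C#C)(CO)O2)[C@@]2(C)CCCC(C)(C)[C@H]12 | intermediate
23 | (13S)-9α,13:15,16-diepoxylabd-14-en-6β-ol | O[C@@H]1C[C@@H](C)[C@]2(CC[C@@]3(C=COC3)O2)[C@@]2(C)CCCC(C)(C)[C@H]12 | intermediate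
24 | (13S)-9α,13:15,16-diepoxylabd-14-en-6β-yl acetate | CC(=O)O[C@@H]1C[C@@H](C)[C@]2(CC[C@@]3(C=COC3)O2)[C@@]2(C)CCCC(C)(C)[C@H]12 | target

**Step count and risks**

Total steps: 18. Longest linear sequence: 18 steps (fully linear, from 1).

Steps most likely to fail:

1. Step 8 (C–H lactonization). The iron oxidant may abstract hydrogen at other sites (C8–H, ring A methylenes) or stall at low conversion on the hindered axial C9–H. The fallback sets out from 10 and returns at 11. Acid 10 is converted with 1,1′-carbonyldiimidazole and ammonia into 6-oxo-14,15,16-trinorlabdan-13-amide F1. Irradiation of F1 with PhI(OAc)2 and I2 in 1,2-dichloroethane (Hofmann–Löffler–Freytag-type amidyl radical chemistry) lets the nitrogen radical take H9 through a six-membered transition state. The C9 radical is oxidised and closed by the amide oxygen on the axial α face to 6-oxo-14,15,16-trinorlabdan-13,9α-imidate (iminolactone) F2. Aqueous HCl hydrolysis of F2 gives lactone 11.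

2. Step 4 (lactone to 7-ene). Proton loss from the C8 cation may be unselective (exocyclic 8(17)-ene and tetrasubstituted 8-ene beside the 7-ene), and hydride or methyl shifts may set in under strong acid. The fallback sets out from 6 and returns at 7. Lactone 6 is saponified with KOH to potassium 8α-hydroxy-14,15,16-trinorlabdan-13-oate F3. The carboxylate is methylated with MeI in DMF to methyl 8α-hydroxy-14,15,16-trinorlabdan-13-oate F4. Kinetic dehydration with SOCl2/pyridine at −78 °C, where only a methyl hydrogen is antiperiplanar to the equatorial 8α-oxygen, gives methyl 14,15,16-trinorlabd-8(17)-en-13-oate F5. The exocyclic alkene is then moved into the ring with RhCl3·3H2O in hot ethanol (metal hydride addition–elimination), which should stop at the trisubstituted 7-ene 7 because the tetrasubstituted isomer requires removal of the hindered H9.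

3. Step 17 (ring D closure). The vinylidene may fail to form or to be captured at the neopentyl alcohol, or the metal may ionise the propargylic C13–O9 bond. The fallback sets out from 22 and returns at 23. Anti-Markovnikov hydration of the terminal alkyne by hydroboration with excess dicyclohexylborane and oxidation with NaBO3 gives the C15 aldehyde, which closes with the 16-OH to the lactol (13S)-9α,13:15,16-diepoxylabdane-6β,15-diol F6. Dehydration of the lactol with MsCl/Et3N in CH2Cl2 at −20 °C, with the hindered 6β-OH left alone, gives enol ether 23.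

Further compounds
F1 | step 8 | 6-oxo-14,15,16-trinorlabdan-13-amide | O=C1C[C@@H](C)[C@H](CCC(N)=O)[C@@]2(C)CCCC(C)(C)[C@H]12
F2 | step 8 | 6-oxo-14,15,16-trinorlabdan-13,9α-imidate (iminolactone) | O=C1C[C@@H](C)[C@]2(CCC(=N)O2)[C@@]2(C)CCCC(C)(C)[C@H]12
F3 | step 4 | potassium 8α-hydroxy-14,15,16-trinorlabdan-13-oate | C1C[C@@](C)(O)[C@H](CCC(=O)[O-])[C@@]2(C)CCCC(C)(C)[C@H]12.[K+]
F4 | step 4 | methyl 8α-hydroxy-14,15,16-trinorlabdan-13-oate | C1C[C@@](C)(O)[C@H](CCC(=O)OC)[C@@]2(C)CCCC(C)(C)[C@H]12
F5 | step 4 | methyl 14,15,16-trinorlabd-8(17)-en-13-oate | C1CC(=C)[C@H](CCC(=O)OC)[C@@]2(C)CCCC(C)(C)[C@H]12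
F6 | step 17 | (13S)-9α,13:15,16-diepoxylabdane-6β,15-diol (lactol, both C15 anomers) | O[C@@H]1C[C@@H](C)[C@]2(CC[C@@]3(CC(O)OC3)O2)[C@@]2(C)CCCC(C)(C)[C@H]12
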